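The ten-membered carbocycle is cut at C2–C3, the one ring bond whose two carbons are each allylic (C2 to C1=C10, C3 to C4=C5). With an NH placed between these carbons, ring formation becomes an intramolecular sulfonamide N-allylation that gives an eleven-membered diallylamine. A single nitrogen-deletion step then expels that nitrogen as N2 and joins C2 to C3, contracting the azacycle to the germacradienolide ring with both alkene geometries and the trans C7/C8 lactone already in place. The precursor is the lactone-fused 1-azacycloundeca-3,8-diene (free secondary amine) with C14 as a silyl ether and C15 as a PMB ether. Lactone methylenation and the two acylations follow.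

Key step: step 16

Remark: germacrane numbering is used throughout. With oxygen on C14 and C15 the CIP labels are 1(10)E and 4Z, i.e. a cis ring bond at C1=C10 and a trans ring bond at C4=C5. The C4=C5 olefination must therefore be the ordinary E-selective reaction of a carbonyl-stabilised reagent (carbonyl carbon C3 trans to C6).
Remark: C14 is carried as the acid-stable TBDPS ether, so that it survives the aqueous-acid acetal cleavage and does not migrate in the alkenyl metal. Ethyl 2-(diethoxyphosphoryl)acrylate, ethyl 2-(hydroxymethyl)acrylate and N-(benzyloxy)-N-(pivaloyloxy)-4-(trifluoromethyl)benzamide are taken as purchasable.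

Step 1
Reactants: 1 but-2-yne-1,4-diol
Product: 2 4-((tert-butyldiphenylsilyl)oxy)but-2-yn-1-ol
Conditions: TBDPSCl (1 equiv), imidazole, 1 (4 equiv), DMF, 0 °C to rt
Reagents that add atoms: tert-butyl(chloro)diphenylsilane, CC(C)(C)[Si](Cl)(c1ccccc1)c1ccccc1
Why: Statistical monosilylation of the symmetric diol used in excess is a routine silyl ether formation and gives the mono-ether whose oxygen becomes C14–O.

Step 2
Reactants: 2 mono-TBDPS butynediol
Product: 4 (Z)-4-((tert-butyldiphenylsilyl)oxy)-3-iodobut-2-en-1-ol, via cyclic alkenylalanate 3 (not isolated)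
Conditions: Red-Al, THF, 0 °C; EtOAc quench of excess hydride; then I2, THF, −78 to 0 °C
Reagents that add atoms: iodine, II
Why: Hydroxyl-directed trans-hydroalumination of the propargylic alcohol puts aluminium on the distal alkyne carbon (C10), and iodinolysis with retention gives the Z-iodide, which fixes C14 trans to C2 across the future C1=C10 bond.

Step 3
Reactants: 4 (Z)-iodo alcohol
Product: 5 THP ether of 4
Conditions: 3,4-dihydro-2H-pyran, PPTS (cat.), CH2Cl2, rt
Reagents that add atoms: 3,4-dihydro-2H-pyran, C1=COCCC1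
Why: Acid-catalysed acetalisation (THP protection) masks the C2 hydroxyl for the organometallic steps and is later removed together with the dioxolane.

Step 4
Reactants: 5 THP-protected (Z)-iodide + 6 (S)-epichlorohydrin
Product: 8 (2S,4E)-1-chloro-4-(((tert-butyldiphenylsilyl)oxy)methyl)-6-((tetrahydro-2H-pyran-2-yl)oxy)hex-4-en-2-ol, via alkenylmagnesium chloride 7 (not isolated)
Conditions: i-PrMgCl·LiCl, THF, −20 °C; then CuI (10 mol%), 6, −30 to 0 °C; aq. NH4Cl
Reagents that add atoms: none
Why: Iodine–magnesium exchange gives a configurationally stable alkenylmagnesium species, and copper-catalysed SN2 opening of the epoxide at its CH2 carbon forms C9–C10 while C8 keeps the configuration of (S)-epichlorohydrin.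

Step 5
Reactants: 8 chlorohydrin
Product: 10 (3S,5E)-5-(((tert-butyldiphenylsilyl)oxy)methyl)-7-((tetrahydro-2H-pyran-2-yl)oxy)hepta-1,5-dien-3-ol, via terminal epoxide 9 (not isolated)
Conditions: Me3S+ I− (4 equiv), n-BuLi (3.9 equiv), THF, −20 °C to rt
Reagents that add atoms: trimethylsulfonium iodide, C[S+](C)C.[I-]
Why: The alkoxide closes to the terminal epoxide, and excess dimethylsulfonium methylide opens it at CH2 and eliminates dimethyl sulfide (one-carbon homologation of an epoxide to an allylic alcohol), leaving the C8 stereocentre untouched.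

Step 6
Reactants: 10 allylic alcohol
Product: 11 acrylate ester of 10
Conditions: acryloyl chloride, i-Pr2NEt, CH2Cl2, −20 to 0 °C
Reagents that add atoms: acryloyl chloride, C=CC(Cl)=O
Why: O-Acylation of the secondary allylic alcohol with an acid chloride and a hindered amine base is a routine esterification that assembles the diene for ring closure.

Step 7
Reactants: 11 acrylate
Product: 12 (S)-5-((E)-2-(((tert-butyldiphenylsilyl)oxy)methyl)-4-((tetrahydro-2H-pyran-2-yl)oxy)but-2-en-1-yl)furan-2(5H)-one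
Conditions: Grubbs second-generation catalyst (5 mol%), CH2Cl2 (0.01 M), 40 °C
Reagents that add atoms: none
Why: Ring-closing metathesis between the vinyl group and the acrylate closes the five-membered butenolide with loss of ethene, while the hindered trisubstituted C1=C10 alkene stays out of the reaction.

Step 8
Reactants: 12 butenolide + 13 (1,3-dioxolan-2-ylmethyl)magnesium bromide
Product: 15 (4R,5S)-4-((1,3-dioxolan-2-yl)methyl)-5-((E)-2-(((tert-butyldiphenylsilyl)oxy)methyl)-4-((tetrahydro-2H-pyran-2-yl)oxy)but-2-en-1-yl)dihydrofuran-2(3H)-one, via silyl ketene acetal 14 (not isolated)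
Conditions: 13 (3 equiv), CuBr·SMe2 (0.3 equiv), TMSCl (3 equiv), THF, −78 to −30 °C; sat. aq. NH4Cl
Reagents that add atoms: none
Why: Copper-catalysed, TMSCl-accelerated conjugate addition of the Grignard reagent should occur on the butenolide face anti to the C8 side chain, so C7 is set trans to C8 by substrate control.

Step 9
Reactants: 15 lactone bis-acetal
Product: 16 2-((2S,3R)-2-((E)-2-(((tert-butyldiphenylsilyl)oxy)methyl)-4-hydroxybut-2-en-1-yl)-5-oxotetrahydrofuran-3-yl)acetaldehyde
Conditions: 1 M aq. HCl, THF, rt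
Reagents that add atoms: water, O
Why: Aqueous acid hydrolysis cleaves both acetals in one operation (dioxolane to the C5 aldehyde, THP to the C2 alcohol), while the TBDPS ether and the lactone are stable to these conditions.

Step 10
Reactants: 16 hydroxy aldehyde + 17 ethyl 2-(diethoxyphosphoryl)acrylate + 18 4-methoxybenzyl alcohol
Product: 20 ethyl (E)-4-((2S,3R)-2-((E)-2-(((tert-butyldiphenylsilyl)oxy)methyl)-4-hydroxybut-2-en-1-yl)-5-oxotetrahydrofuran-3-yl)-2-(((4-methoxybenzyl)oxy)methyl)but-2-enoate, via sodium phosphonate carbanion 19 (not isolated)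
Conditions: 18 (1.3 equiv), NaH (1.3 equiv), THF, 0 °C; 17 (1.3 equiv), 0 °C; then 16, −40 to 0 °C
Reagents that add atoms: none
Why: Oxa-Michael addition of the PMB alkoxide to the vinylphosphonate generates the stabilised phosphonate anion, whose Horner–Wadsworth–Emmons reaction with the aldehyde is expected to favour the E-enoate (ester carbon C3 trans to C6, hence C15 cis to C6), with any minor isomer removed by chromatography.

Step 11
Reactants: 20 hydroxy enoate + 21 2-nitrobenzenesulfonamide
Product: 22 ethyl (E)-4-((2S,3R)-2-((E)-2-(((tert-butyldiphenylsilyl)oxy)methyl)-4-((2-nitrophenyl)sulfonamido)but-2-en-1-yl)-5-oxotetrahydrofuran-3-yl)-2-(((4-methoxybenzyl)oxy)methyl)but-2-enoate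
Conditions: 21 (3 equiv), PPh3, DIAD, THF, 0 °C to rt
Reagents that add atoms: none
Why: Mitsunobu N-alkylation of the acidic primary sulfonamide (in excess, to suppress dialkylation) by the primary allylic alcohol puts the nitrogen on C2 by SN2 displacement without touching the enoate or the lactone.

Step 12
Reactants: 22 sulfonamido enoate
Product: 24 (E)-enoic acid corresponding to 22 (C3 carboxylic acid with the lactone intact), via ring-opened dilithium carboxylate 23 (not isolated)
Conditions: LiOH·H2O, THF/H2O, rt; then 1 M HCl to pH 2, EtOAc, rt (PPTS cat. if relactonisation is slow)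
Reagents that add atoms: lithium hydroxide, [Li+].[OH-]
Why: Saponification hydrolyses the ethyl ester while the lactone opens reversibly, and acidification reforms only the five-membered lactone because the E-configured C3 acid cannot reach the C8 hydroxyl.

Step 13
Reactants: 24 enoic acid
Product: 26 N-((E)-3-(((tert-butyldiphenylsilyl)oxy)methyl)-4-((2S,3R)-3-((Z)-4-hydroxy-3-(((4-methoxybenzyl)oxy)methyl)but-2-en-1-yl)-5-oxotetrahydrofuran-2-yl)but-2-en-1-yl)-2-nitrobenzenesulfonamide, via mixed carbonic anhydride 25 (not isolated)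
Conditions: i-BuOCOCl, N-methylmorpholine, THF, −15 °C; then NaBH4, H2O, 0 °C
Reagents that add atoms: none
Why: Activation of the acid as its mixed carbonic anhydride followed by borohydride reduction converts only C3 into the allylic alcohol, since NaBH4 leaves the γ-lactone and the nitroarene untouched at 0 °C.

Step 14
Reactants: 26 sulfonamido allylic alcohol
Product: 27 N-(2-nitrophenylsulfonyl) eleven-membered azacycle (N between C2 and C3)
Conditions: PPh3, DIAD, toluene/THF, slow addition of 26 to 2 mM final concentration, rt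
Reagents that add atoms: none
Why: Intramolecular Fukuyama–Mitsunobu N-alkylation under high dilution closes the eleven-membered ring by SN2 attack of the sulfonamide on the activated C3 alcohol, leaving both alkene geometries unchanged.

Step 15
Reactants: 27 N-nosyl azacycle
Product: 28 eleven-membered secondary amine (NH between C2 and C3) fused to the trans lactone, C14 OTBDPS, C15 OPMB
Conditions: PhSH, K2CO3, MeCN, rt
Reagents that add atoms: none
Why: Fukuyama deprotection, in which thiolate attacks the nitroarene (SNAr through a Meisenheimer adduct) and releases the amine with loss of SO2, leaves the lactone and both ethers intact.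

Step 16
Reactants: 28 eleven-membered diallylamine
Product: 30 (7R,8S)-14-((tert-butyldiphenylsilyl)oxy)-15-((4-methoxybenzyl)oxy)germacra-1(10)E,4Z-dien-12,8-olide, via isodiazene 29 (not isolated)
Conditions: N-(benzyloxy)-N-(pivaloyloxy)-4-(trifluoromethyl)benzamide (1.5 equiv), THF (0.02 M), 45 °C, inert atmosphere
Reagents that add atoms: none
Why: Proposed new method: the secondary amine displaces pivalate at the nitrogen of the anomeric amide, the N-benzyloxy hydrazide so formed expels benzyl 4-(trifluoromethyl)benzoate to give isodiazene 29, and loss of N2 leaves a singlet pair of allyl radicals (C2–C1–C10 and C3–C4–C5) still tethered through C6–C9, which recombines at C2 and C3. The closest established chemistry is nitrogen deletion of benzylic secondary amines and ring contraction of α-aryl saturated azacycles with this reagent class; here both C–N bonds are allylic instead, which should stabilise the radical pair comparably but is untested in a medium ring. The ten-membered carbocycle closes by intramolecular radical–radical recombination, i.e. contraction of the eleven-membered azacycle by extrusion of its nitrogen, so no dilution or template effect is required. No stereocentre is formed, and C7 and C8 are remote and not epimerisable under these neutral conditions, which also lie well below the temperature at which the 1,5-diene product would undergo Cope rearrangement. The step needs C2–C3 coupling with both alkene geometries retained: bond formation at the unsubstituted termini is favoured over coupling at the fully substituted C4 or C10 (which would give six- or eight-membered rings with congested quaternary centres), and collapse of the tethered singlet pair should outrun rotation within the allyl units. A competing 2,3-shift of the allylic isodiazene to a cyclic azo compound would lose N2 to the same radical pair and should not change the outcome.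

Step 17
Reactants: 30 germacradienolide
Product: 33 (7R,8S)-14-((tert-butyldiphenylsilyl)oxy)-15-((4-methoxybenzyl)oxy)germacra-1(10)E,4Z,11(13)-trien-12,8-olide, via Mannich base 31 (not isolated), via trimethylammonium iodide 32 (not isolated)
Conditions: LiHMDS, THF, −78 °C; Eschenmoser's salt, −78 °C to rt; then MeI, rt; then sat. aq. NaHCO3/CH2Cl2, rt
Reagents that add atoms: N,N-dimethylmethyleneiminium iodide (Eschenmoser's salt), C=[N+](C)C.[I-]
Why: Lactone enolate Mannich reaction, N-methylation and base-induced elimination of trimethylamine is the classical α-methylenation of γ-lactones, and the C11 centre formed in passing is destroyed in the elimination.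

Step 18
Reactants: 33 α-methylene lactone
Product: 34 C14 primary allylic alcohol (15-OPMB retained)
Conditions: TBAF, AcOH, THF, 0 °C to rt
Reagents that add atoms: none
Why: Fluoride-mediated desilylation buffered with acetic acid removes the TBDPS ether without conjugate addition to the α-methylene lactone.

Step 19
Reactants: 34 C14 alcohol
Product: 35 C14 acetate (15-OPMB retained)
Conditions: Ac2O, pyridine, DMAP (cat.), CH2Cl2, 0 °C
Reagents that add atoms: acetic anhydride, CC(=O)OC(C)=O
Why: DMAP-catalysed acetylation of the primary allylic alcohol installs the C14 acetate.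

Step 20
Reactants: 35 C14 acetate
Product: 36 (7R,8S)-14-acetoxy-15-hydroxygermacra-1(10)E,4Z,11(13)-trien-12,8-olide
Conditions: DDQ, CH2Cl2/pH 7 buffer, 0 °C
Reagents that add atoms: none
Why: Oxidative PMB ether cleavage with DDQ (benzylic oxidation to the oxocarbenium ion, then hydrolysis) frees the C15 alcohol without affecting the acetate, the diene or the methylene lactone.

Step 21
Reactants: 37 ethyl 2-(hydroxymethyl)acrylate
Product: 38 ethyl 2-(((tert-butyldimethylsilyl)oxy)methyl)acrylate
Conditions: TBSCl, imidazole, CH2Cl2, 0 °C to rt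
Reagents that add atoms: tert-butyl(chloro)dimethylsilane, CC(C)(C)[Si](C)(C)Cl
Why: Silylation of the primary alcohol with TBSCl/imidazole protects the side-chain hydroxyl.

Step 22
Reactants: 38 silyl-protected ester
Product: 39 2-(((tert-butyldimethylsilyl)oxy)methyl)acrylic acid
Conditions: LiOH·H2O, THF/H2O, 0 °C to rt; then citric acid to pH 4
Reagents that add atoms: lithium hydroxide, [Li+].[OH-]
Why: Mild saponification of the ethyl ester gives the acrylic acid with the silyl ether intact.

Step 23
Reactants: 36 C15 alcohol + 39 protected acrylic acid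
Product: 40 15-O-(2-(((tert-butyldimethylsilyl)oxy)methyl)acryloyl) ester of 36
Conditions: N,N'-diisopropylcarbodiimide, DMAP (0.2 equiv), CH2Cl2, 0 °C to rt
Reagents that add atoms: none
Why: Steglich esterification (carbodiimide/DMAP) couples the primary allylic C15 alcohol with the acid under neutral conditions that spare the acetate and the methylene lactone.

Step 24
Reactants: 40 silyl-protected diester
Product: 41 target, (7R,8S)-14-acetoxy-15-((2-(hydroxymethyl)acryloyl)oxy)germacra-1(10)E,4Z,11(13)-trien-12,8-olide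
Conditions: HF·pyridine, pyridine, THF, 0 °C to rt
Reagents that add atoms: none
Why: Buffered fluoride desilylation removes the TBS group without acyl migration or conjugate addition and gives the target.

Compound list
1 | but-2-yne-1,4-diol | OCC#CCO | starting material
2 | 4-((tert-butyldiphenylsilyl)oxy)but-2-yn-1-ol | OCC#CCO[Si](c1ccccc1)(c1ccccc1)C(C)(C)C | intermediate
3 | sodium cyclic alkenylalanate from 2 (five-membered O–Al–C10 chelate, two 2-methoxyethoxy groups on Al) | [Na+].COCCO[Al-]1(OCCOC)OCC=C1CO[Si](c1ccccc1)(c1ccccc1)C(C)(C)C | intermediate (not isolated)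
4 | (Z)-4-((tert-butyldiphenylsilyl)oxy)-3-iodobut-2-en-1-ol | OC/C=C(\I)CO[Si](c1ccccc1)(c1ccccc1)C(C)(C)C | intermediate
5 | 2-(((Z)-4-((tert-butyldiphenylsilyl)oxy)-3-iodobut-2-en-1-yl)oxy)tetrahydro-2H-pyran (THP epimers) | I/C(CO[Si](c1ccccc1)(c1ccccc1)C(C)(C)C)=C\COC1CCCCO1 | intermediate
6 | (S)-epichlorohydrin | ClC[C@@H]1CO1 | starting material
7 | alkenylmagnesium chloride from 5 (Mg in place of I, geometry retained) | Cl[Mg]/C(CO[Si](c1ccccc1)(c1ccccc1)C(C)(C)C)=C\COC1CCCCO1 | intermediate (not isolated)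
8 | (2S,4E)-1-chloro-4-(((tert-butyldiphenylsilyl)oxy)methyl)-6-((tetrahydro-2H-pyran-2-yl)oxy)hex-4-en-2-ol | ClC[C@@H](O)C/C(CO[Si](c1ccccc1)(c1ccccc1)C(C)(C)C)=C\COC1CCCCO1 | intermediate
9 | (S)-2-((E)-2-(((tert-butyldiphenylsilyl)oxy)methyl)-4-((tetrahydro-2H-pyran-2-yl)oxy)but-2-en-1-yl)oxirane | C1O[C@H]1C/C(CO[Si](c2ccccc2)(c2ccccc2)C(C)(C)C)=C\COC2CCCCO2 | intermediate (not isolated)
10 | (3S,5E)-5-(((tert-butyldiphenylsilyl)oxy)methyl)-7-((tetrahydro-2H-pyran-2-yl)oxy)hepta-1,5-dien-3-ol | C=C[C@@H](O)C/C(CO[Si](c1ccccc1)(c1ccccc1)C(C)(C)C)=C\COC1CCCCO1 | intermediate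
11 | (3S,5E)-5-(((tert-butyldiphenylsilyl)oxy)methyl)-7-((tetrahydro-2H-pyran-2-yl)oxy)hepta-1,5-dien-3-yl acrylate | C=CC(=O)O[C@H](C=C)C/C(CO[Si](c1ccccc1)(c1ccccc1)C(C)(C)C)=C\COC1CCCCO1 | intermediate
12 | (S)-5-((E)-2-(((tert-butyldiphenylsilyl)oxy)methyl)-4-((tetrahydro-2H-pyran-2-yl)oxy)but-2-en-1-yl)furan-2(5H)-one | O=C1C=C[C@H](C/C(CO[Si](c2ccccc2)(c2ccccc2)C(C)(C)C)=C\COC2CCCCO2)O1 | intermediate
13 | (1,3-dioxolan-2-ylmethyl)magnesium bromide | Br[Mg]CC1OCCO1 | starting material
14 | trimethylsilyl ketene acetal of 15 (2-silyloxy-4,5-dihydrofuran) | C[Si](C)(C)OC1=C[C@@H](CC2OCCO2)[C@H](C/C(CO[Si](c2ccccc2)(c2ccccc2)C(C)(C)C)=C\COC2CCCCO2)O1 | intermediate (not isolated)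
15 | (4R,5S)-4-((1,3-dioxolan-2-yl)methyl)-5-((E)-2-(((tert-butyldiphenylsilyl)oxy)methyl)-4-((tetrahydro-2H-pyran-2-yl)oxy)but-2-en-1-yl)dihydrofuran-2(3H)-one (trans) | O=C1C[C@@H](CC2OCCO2)[C@H](C/C(CO[Si](c2ccccc2)(c2ccccc2)C(C)(C)C)=C\COC2CCCCO2)O1 | intermediate
16 | 2-((2S,3R)-2-((E)-2-(((tert-butyldiphenylsilyl)oxy)methyl)-4-hydroxybut-2-en-1-yl)-5-oxotetrahydrofuran-3-yl)acetaldehyde | O=CC[C@@H]1CC(=O)O[C@H]1C/C(CO[Si](c1ccccc1)(c1ccccc1)C(C)(C)C)=C\CO | intermediate
17 | ethyl 2-(diethoxyphosphoryl)acrylate | C=C(C(=O)OCC)P(=O)(OCC)OCC | starting material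
18 | 4-methoxybenzyl alcohol | COc1ccc(CO)cc1 | starting material
19 | sodium salt (α-carbanion) of ethyl 2-(diethoxyphosphoryl)-3-((4-methoxybenzyl)oxy)propanoate | [Na+].CCOC(=O)[C-](COCc1ccc(OC)cc1)P(=O)(OCC)OCC | intermediate (not isolated)
20 | ethyl (E)-4-((2S,3R)-2-((E)-2-(((tert-butyldiphenylsilyl)oxy)methyl)-4-hydroxybut-2-en-1-yl)-5-oxotetrahydrofuran-3-yl)-2-(((4-methoxybenzyl)oxy)methyl)but-2-enoate | CCOC(=O)/C(COCc1ccc(OC)cc1)=C/C[C@@H]1CC(=O)O[C@H]1C/C(CO[Si](c1ccccc1)(c1ccccc1)C(C)(C)C)=C\CO | intermediate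
21 | 2-nitrobenzenesulfonamide | NS(=O)(=O)c1ccccc1[N+](=O)[O-] | starting material
22 | ethyl (E)-4-((2S,3R)-2-((E)-2-(((tert-butyldiphenylsilyl)oxy)methyl)-4-((2-nitrophenyl)sulfonamido)but-2-en-1-yl)-5-oxotetrahydrofuran-3-yl)-2-(((4-methoxybenzyl)oxy)methyl)but-2-enoate | CCOC(=O)/C(COCc1ccc(OC)cc1)=C/C[C@@H]1CC(=O)O[C@H]1C/C(CO[Si](c1ccccc1)(c1ccccc1)C(C)(C)C)=C\CNS(=O)(=O)c1ccccc1[N+](=O)[O-] | intermediate
23 | dilithium salt of the ring-opened C8-hydroxy C3,C12-dicarboxylate of 22 | [Li+].[Li+].[O-]C(=O)/C(COCc1ccc(OC)cc1)=C/C[C@H](CC([O-])=O)[C@@H](O)C/C(CO[Si](c1ccccc1)(c1ccccc1)C(C)(C)C)=C\CNS(=O)(=O)c1ccccc1[N+](=O)[O-] | intermediate (not isolated)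
24 | (E)-4-((2S,3R)-2-((E)-2-(((tert-butyldiphenylsilyl)oxy)methyl)-4-((2-nitrophenyl)sulfonamido)but-2-en-1-yl)-5-oxotetrahydrofuran-3-yl)-2-(((4-methoxybenzyl)oxy)methyl)but-2-enoic acid | OC(=O)/C(COCc1ccc(OC)cc1)=C/C[C@@H]1CC(=O)O[C@H]1C/C(CO[Si](c1ccccc1)(c1ccccc1)C(C)(C)C)=C\CNS(=O)(=O)c1ccccc1[N+](=O)[O-] | intermediate
25 | isobutyl carbonic mixed anhydride of 24 | CC(C)COC(=O)OC(=O)/C(COCc1ccc(OC)cc1)=C/C[C@@H]1CC(=O)O[C@H]1C/C(CO[Si](c1ccccc1)(c1ccccc1)C(C)(C)C)=C\CNS(=O)(=O)c1ccccc1[N+](=O)[O-] | intermediate (not isolated)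
26 | N-((E)-3-(((tert-butyldiphenylsilyl)oxy)methyl)-4-((2S,3R)-3-((Z)-4-hydroxy-3-(((4-methoxybenzyl)oxy)methyl)but-2-en-1-yl)-5-oxotetrahydrofuran-2-yl)but-2-en-1-yl)-2-nitrobenzenesulfonamide | OC/C(COCc1ccc(OC)cc1)=C/C[C@@H]1CC(=O)O[C@H]1C/C(CO[Si](c1ccccc1)(c1ccccc1)C(C)(C)C)=C\CNS(=O)(=O)c1ccccc1[N+](=O)[O-] | intermediate
27 | N-(2-nitrophenylsulfonyl) eleven-membered azacycle: (7R,8S) trans-fused 12,8-olide, N between C2 and C3, C1=C10 E, C4=C5 Z, 14-OTBDPS, 15-OPMB | COc1ccc(COC/C2=C\C[C@@H]3CC(=O)O[C@H]3C/C(CO[Si](c3ccccc3)(c3ccccc3)C(C)(C)C)=C\CN(C2)S(=O)(=O)c2ccccc2[N+](=O)[O-])cc1 | intermediate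
28 | eleven-membered secondary amine: (7R,8S) trans-fused 12,8-olide, NH between C2 and C3, C1=C10 E, C4=C5 Z, 14-OTBDPS, 15-OPMB | COc1ccc(COC/C2=C\C[C@@H]3CC(=O)O[C@H]3C/C(CO[Si](c3ccccc3)(c3ccccc3)C(C)(C)C)=C\CNC2)cc1 | intermediate (key-step precursor)
29 | isodiazene (1,1-diazene) of 28 | COc1ccc(COC/C2=C\C[C@@H]3CC(=O)O[C@H]3C/C(CO[Si](c3ccccc3)(c3ccccc3)C(C)(C)C)=C\C[N+](=[N-])C2)cc1 | intermediate (not isolated)
30 | (7R,8S)-14-((tert-butyldiphenylsilyl)oxy)-15-((4-methoxybenzyl)oxy)germacra-1(10)E,4Z-dien-12,8-olide (trans lactone; ring bond cis at C1=C10, trans at C4=C5) | COc1ccc(COC/C2=C\C[C@@H]3CC(=O)O[C@H]3C/C(CO[Si](c3ccccc3)(c3ccccc3)C(C)(C)C)=C\CC2)cc1 | intermediate (key-step product)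
31 | 11-((dimethylamino)methyl) derivative of 30 (C11 epimers) | COc1ccc(COC/C2=C\C[C@@H]3C(CN(C)C)C(=O)O[C@H]3C/C(CO[Si](c3ccccc3)(c3ccccc3)C(C)(C)C)=C\CC2)cc1 | intermediate (not isolated)
32 | trimethylammonium iodide from 31 | [I-].COc1ccc(COC/C2=C\C[C@@H]3C(C[N+](C)(C)C)C(=O)O[C@H]3C/C(CO[Si](c3ccccc3)(c3ccccc3)C(C)(C)C)=C\CC2)cc1 | intermediate (not isolated)
33 | (7R,8S)-14-((tert-butyldiphenylsilyl)oxy)-15-((4-methoxybenzyl)oxy)germacra-1(10)E,4Z,11(13)-trien-12,8-olide | COc1ccc(COC/C2=C\C[C@@H]3C(=C)C(=O)O[C@H]3C/C(CO[Si](c3ccccc3)(c3ccccc3)C(C)(C)C)=C\CC2)cc1 | intermediate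
34 | (7R,8S)-14-hydroxy-15-((4-methoxybenzyl)oxy)germacra-1(10)E,4Z,11(13)-trien-12,8-olide | COc1ccc(COC/C2=C\C[C@@H]3C(=C)C(=O)O[C@H]3C/C(CO)=C\CC2)cc1 | intermediate
35 | (7R,8S)-14-acetoxy-15-((4-methoxybenzyl)oxy)germacra-1(10)E,4Z,11(13)-trien-12,8-olide | COc1ccc(COC/C2=C\C[C@@H]3C(=C)C(=O)O[C@H]3C/C(COC(C)=O)=C\CC2)cc1 | intermediate
36 | (7R,8S)-14-acetoxy-15-hydroxygermacra-1(10)E,4Z,11(13)-trien-12,8-olide | OC/C1=C\C[C@@H]2C(=C)C(=O)O[C@H]2C/C(COC(C)=O)=C\CC1 | intermediate
37 | ethyl 2-(hydroxymethyl)acrylate | C=C(CO)C(=O)OCC | starting material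
38 | ethyl 2-(((tert-butyldimethylsilyl)oxy)methyl)acrylate | C=C(CO[Si](C)(C)C(C)(C)C)C(=O)OCC | intermediate
39 | 2-(((tert-butyldimethylsilyl)oxy)methyl)acrylic acid | C=C(CO[Si](C)(C)C(C)(C)C)C(=O)O | intermediate
40 | (7R,8S)-14-acetoxy-15-((2-(((tert-butyldimethylsilyl)oxy)methyl)acryloyl)oxy)germacra-1(10)E,4Z,11(13)-trien-12,8-olide | C=C(CO[Si](C)(C)C(C)(C)C)C(=O)OC/C1=C\C[C@@H]2C(=C)C(=O)O[C@H]2C/C(COC(C)=O)=C\CC1 | intermediate
41 | (7R,8S)-14-acetoxy-15-((2-(hydroxymethyl)acryloyl)oxy)germacra-1(10)E,4Z,11(13)-trien-12,8-olide (CNP0126545.1) | C=C(CO)C(=O)OC/C1=C\C[C@@H]2C(=C)C(=O)O[C@H]2C/C(COC(C)=O)=C\CC1 | target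

Total step count: 24 (22 on the main line, 2 for acid 39).
Longest linear sequence: 22 steps (steps 1–20, 23 and 24).

Steps most likely to fail

Step 16. Recombination of the allyl radical pair may go astray: coupling at the substituted termini C4 or C10, disproportionation to trienes, or loss of alkene geometry before the C2–C3 bond forms. The fallback makes the same bond by an established sulfone-anion macrocyclisation and sets out from 20. Appel bromination (CBr4, PPh3) of the C2 alcohol would give the allylic bromide F1, and sodium benzenesulfinate in DMF the C2 phenyl sulfone F2. Saponification and relactonisation as in step 12 would give the acid F3, and mixed-anhydride/NaBH4 reduction as in step 13 the C3 allylic alcohol F4. A second Appel reaction would give the C3 bromide F5. Slow addition of F5 to LiHMDS in THF at high dilution (the allylic sulfone is deprotonated in preference to the lactone) should close the ten-membered ring by intramolecular SN2 alkylation to the cyclic sulfone F6. Reductive desulfonylation (Na/Hg, Na2HPO4, MeOH, −20 °C) comes back to the route at 30.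

Step 8. The acetal-bearing Grignard reagent is a weak nucleophile, so conjugate transfer may be slow enough for recovered butenolide or 1,2-addition at the lactone carbonyl to dominate. The fallback builds the two-carbon aldehyde arm from a vinyl group and sets out from 12. Vinylmagnesium bromide with CuBr·SMe2 (cat.) and TMSCl in THF at −78 °C would give, by the same anti addition, the trans vinyl lactone F7. Chemoselective hydroboration of the monosubstituted alkene with 9-BBN and NaBO3 oxidation would give the primary alcohol F8, and Dess–Martin oxidation the THP-protected aldehyde F9. THP removal with AcOH/THF/H2O at 45 °C comes back to the route at 16.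

Step 14. Intermolecular N-alkylation (oligomerisation) or elimination of the activated alcohol may outrun closure of the eleven-membered ring. The fallback separates activation from ring closure and sets out from 26. Appel bromination would give the isolated allylic bromide F10. Slow addition of F10 to Cs2CO3 and Bu4NI in MeCN at 60 °C (2 mM) should effect intramolecular alkylation of the caesium sulfonamide and comes back to the route at 27.

Further compounds
F1 | step 16 | ethyl (E)-4-((2S,3R)-2-((E)-4-bromo-2-(((tert-butyldiphenylsilyl)oxy)methyl)but-2-en-1-yl)-5-oxotetrahydrofuran-3-yl)-2-(((4-methoxybenzyl)oxy)methyl)but-2-enoate | CCOC(=O)/C(COCc1ccc(OC)cc1)=C/C[C@@H]1CC(=O)O[C@H]1C/C(CO[Si](c1ccccc1)(c1ccccc1)C(C)(C)C)=C\CBr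
F2 | step 16 | C2 phenyl sulfone analogue of F1 | CCOC(=O)/C(COCc1ccc(OC)cc1)=C/C[C@@H]1CC(=O)O[C@H]1C/C(CO[Si](c1ccccc1)(c1ccccc1)C(C)(C)C)=C\CS(=O)(=O)c1ccccc1
F3 | step 16 | C3 carboxylic acid from F2 | OC(=O)/C(COCc1ccc(OC)cc1)=C/C[C@@H]1CC(=O)O[C@H]1C/C(CO[Si](c1ccccc1)(c1ccccc1)C(C)(C)C)=C\CS(=O)(=O)c1ccccc1
F4 | step 16 | C3 allylic alcohol from F3 | OC/C(COCc1ccc(OC)cc1)=C/C[C@@H]1CC(=O)O[C@H]1C/C(CO[Si](c1ccccc1)(c1ccccc1)C(C)(C)C)=C\CS(=O)(=O)c1ccccc1
F5 | step 16 | C3 allylic bromide from F4 | BrC/C(COCc1ccc(OC)cc1)=C/C[C@@H]1CC(=O)O[C@H]1C/C(CO[Si](c1ccccc1)(c1ccccc1)C(C)(C)C)=C\CS(=O)(=O)c1ccccc1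
F6 | step 16 | 2-(phenylsulfonyl) derivative of 30 (C2 epimers) | COc1ccc(COC/C2=C\C[C@@H]3CC(=O)O[C@H]3C/C(CO[Si](c3ccccc3)(c3ccccc3)C(C)(C)C)=C\C(C2)S(=O)(=O)c2ccccc2)cc1
F7 | step 8 | trans 4-vinyl lactone from 12 (vinyl on C7 anti to the C8 side chain) | C=C[C@@H]1CC(=O)O[C@H]1C/C(CO[Si](c1ccccc1)(c1ccccc1)C(C)(C)C)=C\COC1CCCCO1
F8 | step 8 | 2-hydroxyethyl lactone from F7 | OCC[C@@H]1CC(=O)O[C@H]1C/C(CO[Si](c1ccccc1)(c1ccccc1)C(C)(C)C)=C\COC1CCCCO1
F9 | step 8 | THP-protected form of aldehyde 16 | O=CC[C@@H]1CC(=O)O[C@H]1C/C(CO[Si](c1ccccc1)(c1ccccc1)C(C)(C)C)=C\COC1CCCCO1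
F10 | step 14 | C3 allylic bromide from 26 | BrC/C(COCc1ccc(OC)cc1)=C/C[C@@H]1CC(=O)O[C@H]1C/C(CO[Si](c1ccccc1)(c1ccccc1)C(C)(C)C)=C\CNS(=O)(=O)c1ccccc1[N+](=O)[O-]
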